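**Remarks on the chemistry (assumptions)**
- The target has no stereocentre and is achiral, so no step has to set or protect configuration.
- The target is drawn as the free aryl hydrogen sulfate; the last step is therefore taken to end with proton exchange of the pyridinium salt.

**Retrosynthetic overview**
- The sulfate comes from the ring-A phenol, and that phenol from an aryl pinacol boronate (C–B to C–O).
- Feature: in ring A (C1 OSO3H, C2 OAr, C3 Br, C4 H, C5 Br, C6 H) the run C3–C6 reads Br, H, Br, H, as in C3–C6 of 3,5-dibromo-2-pyrone; C1 and C2 are the two carbons of an alkyne bearing boron and the aryloxy group.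
- Key disconnection: bonds C2–C3 and C1–C6 of ring A, made by [4+2] cycloaddition of the pyrone with an aryloxyethynyl boronate and loss of CO2.
- The ynol-ether boronate comes from the ring B–C phenol by O-vinylation, bromination/dehydrobromination and amide-base elimination/borylation. Organolithium reagents and hot copper(I) are avoided because of five Ar–Br and one Ar–I.
- Rings B and C are bought as benzenes (guaiacol tribrominated; 4-bromo-1-fluoro-2-nitrobenzene joined by SNAr, then NO2 to I). Ring A is the only ring formed and is formed last.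

Key step: step 10

**Route**

Step 1
Reactants: 1 guaiacol (2-methoxyphenol)
Product: 2 2,3,4-tribromo-6-methoxyphenol (4,5,6-tribromoguaiacol)
Conditions: Br2 (3.2 equiv), AcOH, 15 °C to rt
Reagents that add atoms: bromine, BrBr
Why: Electrophilic aromatic bromination, in which the free OH directs to its para and ortho positions and OMe to its para position, so the position between OMe and the first bromine stays H and the deactivated ring should stop at the tribromide without a Lewis acid.

Step 2
Reactants: 2 2,3,4-tribromo-6-methoxyphenol; 3 4-bromo-1-fluoro-2-nitrobenzene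
Product: 4 1,2,3-tribromo-4-(4-bromo-2-nitrophenoxy)-5-methoxybenzene
Conditions: K2CO3, DMF, 80 °C
Reagents that add atoms: none
Why: Nucleophilic aromatic substitution (SNAr) of the fluoride ortho to the nitro group by the acidic, hindered phenoxide; the bromine of 3 is meta to the nitro group and is not activated.

Step 3
Reactants: 4 1,2,3-tribromo-4-(4-bromo-2-nitrophenoxy)-5-methoxybenzene
Product: 5 5-bromo-2-(2,3,4-tribromo-6-methoxyphenoxy)aniline
Conditions: Fe powder, AcOH, EtOH, 70 °C
Reagents that add atoms: none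
Why: Béchamp-type dissolving-iron reduction, which reduces the nitro group and leaves the aryl bromides, as catalytic hydrogenation might not.

Step 4
Reactants: 5 5-bromo-2-(2,3,4-tribromo-6-methoxyphenoxy)aniline
Product: 7 1,2,3-tribromo-4-(4-bromo-2-iodophenoxy)-5-methoxybenzene, via arenediazonium tosylate 6 (not isolated)
Conditions: p-TsOH·H2O, NaNO2, KI, MeCN–H2O, 10 °C to rt
Reagents that add atoms: potassium iodide, [K+].[I-] (sodium nitrite, [Na+].[O-]N=O, puts nitrogen only into 6)
Why: Diazotisation and copper-free Sandmeyer-type iododediazoniation; both positions of ring B ortho to the ether oxygen are substituted, so Pschorr-type closure to a dibenzofuran is blocked.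

Step 5
Reactants: 7 1,2,3-tribromo-4-(4-bromo-2-iodophenoxy)-5-methoxybenzene
Product: 8 3,4,5-tribromo-2-(4-bromo-2-iodophenoxy)phenol
Conditions: BBr3, CH2Cl2, −78 °C to rt; then H2O
Reagents that add atoms: none
Why: Lewis-acid cleavage of the aryl methyl ether (bromide attacks the methyl group of the boron-bound oxonium); the diaryl ether and the aryl halides are inert to BBr3.

Step 6
Reactants: 8 3,4,5-tribromo-2-(4-bromo-2-iodophenoxy)phenol
Product: 9 1,2,3-tribromo-4-(4-bromo-2-iodophenoxy)-5-(ethenyloxy)benzene
Conditions: 2,4,6-trivinylcyclotriboroxane–pyridine (0.7 equiv), Cu(OAc)2 (2 equiv), pyridine, CH2Cl2, rt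
Reagents that add atoms: 2,4,6-trivinylcyclotriboroxane–pyridine complex, C=CB1OB(C=C)OB(C=C)O1.c1ccncc1
Why: Chan–Lam-type oxidative copper(II) O-vinylation of a phenol with a vinylboron reagent at room temperature, where Ar–I and Ar–Br are not engaged as they could be under hot copper(I) Ullmann conditions.

Step 7
Reactants: 9 1,2,3-tribromo-4-(4-bromo-2-iodophenoxy)-5-(ethenyloxy)benzene
Product: 11 1,2,3-tribromo-4-(4-bromo-2-iodophenoxy)-5-{[(Z)-2-bromoethenyl]oxy}benzene, via 1,2-dibromoethyl ether 10 (not isolated)
Conditions: Br2 (1.0 equiv), CH2Cl2, −78 °C; then i-Pr2NEt, −78 °C to 40 °C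
Reagents that add atoms: bromine, BrBr
Why: Bromine addition to the enol-ether double bond, far faster than substitution on the deactivated rings, then amine-induced dehydrobromination of the oxygen-activated α-bromo ether, which should give mainly the Z 2-bromovinyl ether; any E or 1-bromovinyl isomer leads to the same alkyne in step 8.

Step 8
Reactants: 11 1,2,3-tribromo-4-(4-bromo-2-iodophenoxy)-5-{[(Z)-2-bromoethenyl]oxy}benzene
Product: 15 2-{[3,4,5-tribromo-2-(4-bromo-2-iodophenoxy)phenoxy]ethynyl}-4,4,5,5-tetramethyl-1,3,2-dioxaborolane, via terminal ynol ether 12 (not isolated), via sodium acetylide 13 (not isolated), via sodium alkynylborate 14 (not isolated)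
Conditions: NaHMDS (2.2 equiv), THF, −78 to −40 °C; i-PrOBpin, −78 °C; HCl in Et2O (1.2 equiv), −78 °C to rt; filtered and used crude
Reagents that add atoms: 2-isopropoxy-4,4,5,5-tetramethyl-1,3,2-dioxaborolane, CC(C)OB1OC(C)(C)C(C)(C)O1
Why: Anti E2 dehydrobromination by the hindered amide (the hydrogen on the oxygen-bearing carbon is trans to bromine), deprotonation of the alkyne by the second equivalent, and acetylide borylation with collapse of the ate complex by anhydrous acid; a silylamide does not undergo halogen–metal exchange with Ar–I or Ar–Br.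

Step 9
Reactants: 16 coumalic acid (2-oxo-2H-pyran-5-carboxylic acid)
Product: 17 3,5-dibromo-2H-pyran-2-one
Conditions: NBS (2.5 equiv), LiOAc, MeCN–H2O, rt
Reagents that add atoms: N-bromosuccinimide, O=C1CCC(=O)N1Br
Why: Hunsdiecker-type bromodecarboxylation at C5 (ipso-bromination of the carboxylate carbon with loss of CO2) together with electrophilic bromination at C3 of the pyrone.

Step 10
Reactants: 15 2-{[3,4,5-tribromo-2-(4-bromo-2-iodophenoxy)phenoxy]ethynyl}-4,4,5,5-tetramethyl-1,3,2-dioxaborolane; 17 3,5-dibromo-2H-pyran-2-one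
Product: 19 2-{3,5-dibromo-2-[3,4,5-tribromo-2-(4-bromo-2-iodophenoxy)phenoxy]phenyl}-4,4,5,5-tetramethyl-1,3,2-dioxaborolane, via bicyclic lactone 18 (not isolated)
Conditions: 17 (1.5 equiv), toluene, 120 °C, sealed tube, dark
Reagents that add atoms: none
Why: Proposed new method: the electron-poor diene C3=C4–C5=C6 of 17 and the push–pull alkyne of 15 should combine in a thermal, asynchronous [4+2] cycloaddition to the 2-oxabicyclo[2.2.2]octadienone 18, which expels CO2 by retro-[4+2] and leaves ring A as a benzene; the closest known reactions are the cycloaddition–decarboxylation of 2-pyrones with alkynyl pinacol boronates to aryl boronates and the inverse-demand additions of enol ethers to 3,5-dibromo-2-pyrone. Ring A is closed intermolecularly, both new C–C bonds (oxygen-bearing alkyne carbon to pyrone C3, boron-bearing carbon to pyrone C6) forming in the cycloaddition and aromaticity arising from loss of CO2 without an oxidant. No stereocentre survives, because the two bridgehead centres of 18 become sp2. The step needs one regiochemistry, and the ynol-ether polarisation should supply it: the boron-bearing carbon is the nucleophilic terminus (β to oxygen) and should attack the electrophilic C6 of the pyrone, the same orientation in which enol ethers place their alkoxy carbon next to the brominated C3, and the pinacol boronate also stays away from the C3 bromine. An aryl ynol ether has no hydrogen that could be transferred in a retro-ene fragmentation to a ketene, and Ar–Br, Ar–I and the boronate are inert under purely thermal conditions.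

Step 11
Reactants: 19 2-{3,5-dibromo-2-[3,4,5-tribromo-2-(4-bromo-2-iodophenoxy)phenoxy]phenyl}-4,4,5,5-tetramethyl-1,3,2-dioxaborolane
Product: 20 3,5-dibromo-2-[3,4,5-tribromo-2-(4-bromo-2-iodophenoxy)phenoxy]phenol
Conditions: NaBO3·4H2O, THF–H2O, rt
Reagents that add atoms: sodium perborate tetrahydrate, [Na+].[O-]OB=O.O.O.O.O
Why: Oxidation of an aryl boronate by perborate (1,2-aryl shift from boron to oxygen in the peroxoborate, then hydrolysis), mild enough to leave the aryl iodide untouched.

Step 12
Reactants: 20 3,5-dibromo-2-[3,4,5-tribromo-2-(4-bromo-2-iodophenoxy)phenoxy]phenol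
Product: 22 3,5-dibromo-2-[3,4,5-tribromo-2-(4-bromo-2-iodophenoxy)phenoxy]phenyl hydrogen sulfate (bromoiesol B sulfate), via pyridinium aryl sulfate 21 (not isolated)
Conditions: SO3·pyridine, pyridine, 40 °C; then Dowex 50W (H+ form), MeOH–H2O, 0 °C
Reagents that add atoms: sulfur trioxide–pyridine complex, O=S(=O)([O-])[n+]1ccccc1
Why: O-Sulfation of the phenol by the sulfur trioxide–amine complex, then cation exchange of pyridinium for a proton on the acidic resin; the electron-poor aryl sulfate should tolerate the brief cold acid contact.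

**Compound list**
1 | guaiacol (2-methoxyphenol) | COc1ccccc1O | starting material
2 | 2,3,4-tribromo-6-methoxyphenol | COc1cc(Br)c(Br)c(Br)c1O | intermediate
3 | 4-bromo-1-fluoro-2-nitrobenzene | O=[N+]([O-])c1cc(Br)ccc1F | starting material
4 | 1,2,3-tribromo-4-(4-bromo-2-nitrophenoxy)-5-methoxybenzene | COc1cc(Br)c(Br)c(Br)c1Oc1ccc(Br)cc1[N+](=O)[O-] | intermediate
5 | 5-bromo-2-(2,3,4-tribromo-6-methoxyphenoxy)aniline | COc1cc(Br)c(Br)c(Br)c1Oc1ccc(Br)cc1N | intermediate
6 | 5-bromo-2-(2,3,4-tribromo-6-methoxyphenoxy)benzenediazonium p-toluenesulfonate | COc1cc(Br)c(Br)c(Br)c1Oc1ccc(Br)cc1[N+]#N.Cc1ccc(cc1)S(=O)(=O)[O-] | intermediate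
7 | 1,2,3-tribromo-4-(4-bromo-2-iodophenoxy)-5-methoxybenzene | COc1cc(Br)c(Br)c(Br)c1Oc1ccc(Br)cc1I | intermediate
8 | 3,4,5-tribromo-2-(4-bromo-2-iodophenoxy)phenol | Oc1cc(Br)c(Br)c(Br)c1Oc1ccc(Br)cc1I | intermediate
9 | 1,2,3-tribromo-4-(4-bromo-2-iodophenoxy)-5-(ethenyloxy)benzene | C=COc1cc(Br)c(Br)c(Br)c1Oc1ccc(Br)cc1I | intermediate
10 | 1,2,3-tribromo-4-(4-bromo-2-iodophenoxy)-5-(1,2-dibromoethoxy)benzene (racemic) | BrCC(Br)Oc1cc(Br)c(Br)c(Br)c1Oc1ccc(Br)cc1I | intermediate
11 | 1,2,3-tribromo-4-(4-bromo-2-iodophenoxy)-5-{[(Z)-2-bromoethenyl]oxy}benzene | Br/C=C\Oc1cc(Br)c(Br)c(Br)c1Oc1ccc(Br)cc1I | intermediate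
12 | 1,2,3-tribromo-4-(4-bromo-2-iodophenoxy)-5-(ethynyloxy)benzene | C#COc1cc(Br)c(Br)c(Br)c1Oc1ccc(Br)cc1I | intermediate
13 | sodium [3,4,5-tribromo-2-(4-bromo-2-iodophenoxy)phenoxy]acetylide | [Na+].[C-]#COc1cc(Br)c(Br)c(Br)c1Oc1ccc(Br)cc1I | intermediate
14 | sodium isopropoxy(pinacolato){[3,4,5-tribromo-2-(4-bromo-2-iodophenoxy)phenoxy]ethynyl}borate | [Na+].CC(C)O[B-]1(C#COc2cc(Br)c(Br)c(Br)c2Oc2ccc(Br)cc2I)OC(C)(C)C(C)(C)O1 | intermediate
15 | 2-{[3,4,5-tribromo-2-(4-bromo-2-iodophenoxy)phenoxy]ethynyl}-4,4,5,5-tetramethyl-1,3,2-dioxaborolane | CC1(C)OB(C#COc2cc(Br)c(Br)c(Br)c2Oc2ccc(Br)cc2I)OC1(C)C | intermediate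
16 | coumalic acid | O=C(O)c1ccc(=O)oc1 | starting material
17 | 3,5-dibromo-2H-pyran-2-one | O=c1occ(Br)cc1Br | intermediate
18 | 4,7-dibromo-5-[3,4,5-tribromo-2-(4-bromo-2-iodophenoxy)phenoxy]-6-(4,4,5,5-tetramethyl-1,3,2-dioxaborolan-2-yl)-2-oxabicyclo[2.2.2]octa-5,7-dien-3-one (racemic) | O=C1OC2C(Br)=CC1(Br)C(Oc3cc(Br)c(Br)c(Br)c3Oc3ccc(Br)cc3I)=C2B4OC(C)(C)C(C)(C)O4 | intermediate
19 | 2-{3,5-dibromo-2-[3,4,5-tribromo-2-(4-bromo-2-iodophenoxy)phenoxy]phenyl}-4,4,5,5-tetramethyl-1,3,2-dioxaborolane | CC1(C)OB(c2cc(Br)cc(Br)c2Oc2cc(Br)c(Br)c(Br)c2Oc2ccc(Br)cc2I)OC1(C)C | intermediate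
20 | 3,5-dibromo-2-[3,4,5-tribromo-2-(4-bromo-2-iodophenoxy)phenoxy]phenol | Oc1cc(Br)cc(Br)c1Oc1cc(Br)c(Br)c(Br)c1Oc1ccc(Br)cc1I | intermediate
21 | pyridinium 3,5-dibromo-2-[3,4,5-tribromo-2-(4-bromo-2-iodophenoxy)phenoxy]phenyl sulfate | [O-]S(=O)(=O)Oc1cc(Br)cc(Br)c1Oc1cc(Br)c(Br)c(Br)c1Oc1ccc(Br)cc1I.c1cc[nH+]cc1 | intermediate
22 | 3,5-dibromo-2-[3,4,5-tribromo-2-(4-bromo-2-iodophenoxy)phenoxy]phenyl hydrogen sulfate (bromoiesol B sulfate) | O=S(=O)(O)Oc1cc(Br)cc(Br)c1Oc1cc(Br)c(Br)c(Br)c1Oc1ccc(Br)cc1I | target

**Count**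
Total steps: 12. Longest linear sequence: 11 (steps 1–8 and 10–12; step 9 is the one-step branch to the pyrone).

**Steps most likely to fail, with fallbacks**

Step 10 (key step, proposed new method). The cycloaddition may be too slow because the aryloxy donor is weakened by the electron-poor aryl group and the boronate. The ynol-ether boronate may also hydrolyse or oligomerise before it reacts, or the alkyne may add in the reverse orientation. The fallback attaches ring A ready-made by known chemistry and sets out from phenol 8. SNAr of 8 on commercial 3,5-dibromo-2-fluorobenzaldehyde (Cs2CO3, DMF, 90 °C), whose fluoride is activated by the ortho formyl group, should give 3,5-dibromo-2-[3,4,5-tribromo-2-(4-bromo-2-iodophenoxy)phenoxy]benzaldehyde F1. Baeyer–Villiger oxidation (mCPBA, CH2Cl2, rt) should then give 3,5-dibromo-2-[3,4,5-tribromo-2-(4-bromo-2-iodophenoxy)phenoxy]phenyl formate F2. Methanolysis (K2CO3, MeOH, 0 °C) would give phenol 20, where the route is rejoined before step 12.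

Step 8. The amide may add to the electron-poor ynol ether or displace the aryloxide, the sodium aryloxyacetylide may decompose before borylation, and the acid used to collapse the ate complex may protodeboronate or add across the ynol ether. The fallback sets out from 11 and separates alkyne formation from borylation. Dehydrobromination with t-BuOK (2.2 equiv, THF, −40 °C, NH4Cl quench) gives the terminal ynol ether 12, which is isolated. Catalytic C–H borylation of the terminal alkyne (NHC–silver chloride catalyst, Cs2CO3, i-PrOBpin, MeCN, rt) then gives 15 without a stoichiometric metal acetylide or an acid step. It comes back at 15 and makes no compound outside the list (F0).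

Step 6. Transmetalation and C–O bond formation at copper may be slow for this hindered, acidic phenol, so that vinyl transfer stalls and the boroxine is consumed by homocoupling. The fallback sets out from 8 and builds the vinyl group by alkylation and elimination. O-Alkylation with excess 1,2-dibromoethane (K2CO3, MeCN, reflux) should give 1,2,3-tribromo-4-(4-bromo-2-iodophenoxy)-5-(2-bromoethoxy)benzene F3. E2 elimination with t-BuOK (THF, 0 °C to rt) then gives vinyl ether 9, where the route is rejoined before step 7.

**Further compounds**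
F1 | step 10 | 3,5-dibromo-2-[3,4,5-tribromo-2-(4-bromo-2-iodophenoxy)phenoxy]benzaldehyde | O=Cc1cc(Br)cc(Br)c1Oc1cc(Br)c(Br)c(Br)c1Oc1ccc(Br)cc1I
F2 | step 10 | 3,5-dibromo-2-[3,4,5-tribromo-2-(4-bromo-2-iodophenoxy)phenoxy]phenyl formate | O=COc1cc(Br)cc(Br)c1Oc1cc(Br)c(Br)c(Br)c1Oc1ccc(Br)cc1I
F0 | step 8 | none | none
F3 | step 6 | 1,2,3-tribromo-4-(4-bromo-2-iodophenoxy)-5-(2-bromoethoxy)benzene | BrCCOc1cc(Br)c(Br)c(Br)c1Oc1ccc(Br)cc1I
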